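**Plan**

- Retrosynthesis: the senecioate is cut first at the C1'–O acyl bond. Ring A is then cut at C1–C2, C3–C4 and C4–C4a into a carbene carbon (C1), a two-carbon alkyne (C2, C3) and one carbonyl ligand (C4). The carbene goes back to an aryl bromide, and the side chain is cut at C1'–C2' (allyl addition to an aldehyde) and C3'=C4' (cross-metathesis).
- Enabling feature: ring A (C1–C4) has only hydrogen at C2 and C3 and oxygen at C1 and C4. C8a has the methoxy-bearing C8 as one neighbour, so a new ring can close only at C4a. Ring B (C5 OH, C7 chain, C8 OMe) maps onto 2,5-dihydroxybenzaldehyde, whose two hydroxyls differ by hydrogen bonding to the formyl group.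
- Forward, ring B is bought: its free hydroxyl is silylated, bromine is placed at the future C8a, the chelated hydroxyl is methylated, and the formyl carbon becomes C1' by allylboration, followed by cross-metathesis to the prenyl terminus and silylation.
- Ring A is grown last from the aryl(methoxy)carbene chromium complex, trimethylsilylacetylene and CO. Oxidation then gives a quinone in ring A only, fluoride removes all silicon, and the C1' ester is made at the end.
- Stereochemistry: the only stereocentre, C1' (R), is set by reagent-controlled Brown allylboration with the borane from (−)-α-pinene (Re-face attack), and its C–O bond is never broken afterwards.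

Key step: step 8

Remark: quinone locants are those of the target drawn with C1=O beside the C8 methoxy and C4=O beside the C5 hydroxyl (chain on C7, carbinol carbon C1'); naphthols are numbered from their hydroxyl carbon; (+)-B-allyldiisopinocampheylborane is assumed to be bought as its pentane solution.

**Route**

Step 1
Reactants: 1 2,5-dihydroxybenzaldehyde
Product: 2 5-(tert-butyldimethylsilyloxy)-2-hydroxybenzaldehyde
Conditions: TBSCl (1.05 equiv), imidazole, DMF, 0 °C
Reagents that add atoms: tert-butyldimethylsilyl chloride, CC(C)(C)[Si](C)(C)Cl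
Why: Silyl ether formation, in which the C2 hydroxyl is hydrogen-bonded to the formyl group and shielded, so one equivalent of silyl chloride should react at the free C5 hydroxyl only.

Step 2
Reactants: 2 5-(tert-butyldimethylsilyloxy)-2-hydroxybenzaldehyde
Product: 3 3-bromo-5-(tert-butyldimethylsilyloxy)-2-hydroxybenzaldehyde
Conditions: NBS, MeCN, 0 °C to rt
Reagents that add atoms: N-bromosuccinimide, O=C1CCC(=O)N1Br
Why: Electrophilic aromatic bromination, directed by the free hydroxyl to its only open ortho position (C3, meta to the formyl group), whereas the positions next to the silyl ether are ortho or para to the deactivating formyl group.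

Step 3
Reactants: 3 3-bromo-5-(tert-butyldimethylsilyloxy)-2-hydroxybenzaldehyde
Product: 4 3-bromo-5-(tert-butyldimethylsilyloxy)-2-methoxybenzaldehyde
Conditions: MeI, K2CO3, acetone, 40 °C
Reagents that add atoms: iodomethane, CI
Why: Williamson ether synthesis on the only acidic site, the chelated phenol, under dry, weakly basic conditions that an aryl silyl ether tolerates.

Step 4
Reactants: 4 3-bromo-5-(tert-butyldimethylsilyloxy)-2-methoxybenzaldehyde
Product: 6 (R)-1-[3-bromo-5-(tert-butyldimethylsilyloxy)-2-methoxyphenyl]but-3-en-1-ol, via diisopinocampheylborinate ester 5 (not isolated)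
Conditions: (+)-Ipc2B(allyl) (from (−)-α-pinene), Et2O, −78 °C; then HOCH2CH2NH2, rt
Reagents that add atoms: (+)-B-allyldiisopinocampheylborane, C=CCB([C@H]1C[C@H]2C[C@@H]([C@@H]1C)C2(C)C)[C@H]1C[C@H]2C[C@@H]([C@@H]1C)C2(C)C
Why: Brown asymmetric allylboration, in which the borane derived from (−)-α-pinene delivers allyl through a chair six-membered transition state to the Re face of an aryl aldehyde and so sets C1' as R under reagent control, after which ethanolamine frees the alcohol from boron without base or oxidant.

Step 5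
Reactants: 6 (R)-1-[3-bromo-5-(tert-butyldimethylsilyloxy)-2-methoxyphenyl]but-3-en-1-ol
Product: 7 (R)-1-[3-bromo-5-(tert-butyldimethylsilyloxy)-2-methoxyphenyl]-4-methylpent-3-en-1-ol
Conditions: 2-methylbut-2-ene (excess), second-generation Grubbs catalyst RuCl2(=CHPh)(H2IMes)(PCy3) (5 mol %), CH2Cl2, 40 °C
Reagents that add atoms: 2-methylbut-2-ene, CC=C(C)C
Why: Olefin cross-metathesis of a terminal alkene with excess 2-methylbut-2-ene installs the isopropylidene terminus with loss of propene and leaves the aryl bromide, the free carbinol and the stereocentre untouched.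

Step 6
Reactants: 7 (R)-1-[3-bromo-5-(tert-butyldimethylsilyloxy)-2-methoxyphenyl]-4-methylpent-3-en-1-ol
Product: 8 (R)-1-bromo-5-(tert-butyldimethylsilyloxy)-3-[1-(tert-butyldimethylsilyloxy)-4-methylpent-3-en-1-yl]-2-methoxybenzene
Conditions: TBSOTf, 2,6-lutidine, CH2Cl2, −78 °C
Reagents that add atoms: tert-butyldimethylsilyl trifluoromethanesulfonate, CC(C)(C)[Si](C)(C)OS(=O)(=O)C(F)(F)F
Why: Silylation of a hindered secondary benzylic alcohol with a silyl triflate and a non-nucleophilic base masks the carbinol for the organolithium step and, since only the O–H bond reacts, keeps the configuration.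

Step 7
Reactants: 8 (R)-1-bromo-5-(tert-butyldimethylsilyloxy)-3-[1-(tert-butyldimethylsilyloxy)-4-methylpent-3-en-1-yl]-2-methoxybenzene; 9 chromium hexacarbonyl
Product: 12 pentacarbonyl[(R)-{5-(tert-butyldimethylsilyloxy)-3-[1-(tert-butyldimethylsilyloxy)-4-methylpent-3-en-1-yl]-2-methoxyphenyl}(methoxy)methylidene]chromium, via aryllithium 10 (not isolated), via lithium acylchromate 11 (not isolated)
Conditions: t-BuLi (2 equiv), Et2O, −78 °C; Cr(CO)6, −78 °C to rt; then Me3OBF4, CH2Cl2, 0 °C
Reagents that add atoms: trimethyloxonium tetrafluoroborate, C[O+](C)C.F[B-](F)(F)F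
Why: Fischer carbene synthesis, in which bromine–lithium exchange at −78 °C outruns any deprotonation, the aryllithium adds to a carbonyl ligand of Cr(CO)6, and the acylchromate is O-methylated by the hard oxonium salt.

Step 8
Reactants: 12 pentacarbonyl[(R)-{5-(tert-butyldimethylsilyloxy)-3-[1-(tert-butyldimethylsilyloxy)-4-methylpent-3-en-1-yl]-2-methoxyphenyl}(methoxy)methylidene]chromium; 13 trimethylsilylacetylene
Product: 15 (R)-8-(tert-butyldimethylsilyloxy)-6-[1-(tert-butyldimethylsilyloxy)-4-methylpent-3-en-1-yl]-4,5-dimethoxy-2-(trimethylsilyl)naphthalen-1-ol, via tricarbonylchromium naphthol complex 14 (not isolated)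
Conditions: 13 (2 equiv), THF, 50 °C; then air, rt
Reagents that add atoms: none
Why: Loss of one CO from 12, helped by the ortho methoxy oxygen taking the vacant site on chromium, lets the alkyne bind and insert into the Cr=C bond (C1–C2), and the vinylcarbene so formed takes up a carbonyl ligand (C3–C4) to give a chromium-bound dienylketene. The closest known reaction type is the Dötz benzannulation of aryl(alkoxy)carbene chromium complexes with a silylalkyne serving as an acetylene equivalent. Ring A closes by thermal six-electron electrocyclisation of this ketene onto the free ortho carbon (C4–C4a), and enolisation of the dienone gives the 4-methoxy-1-naphthol as its Cr(CO)3 complex 14, which air demetallates to 15. No stereocentre is formed, and C1' is remote from the metal and not ionisable under these neutral conditions. The step needs site selectivity of closure, secured because the other ortho position carries the methoxy group, whereas the orientation of the alkyne (silicon expected next to the new hydroxyl) is immaterial because silicon is later exchanged for hydrogen on a ring that has hydrogen at both C2 and C3. The small trimethylsilyl group is chosen so that the silylketene keeps the geometry needed for ring closure and is not released as a stable vinylketene.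

Step 9
Reactants: 15 (R)-8-(tert-butyldimethylsilyloxy)-6-[1-(tert-butyldimethylsilyloxy)-4-methylpent-3-en-1-yl]-4,5-dimethoxy-2-(trimethylsilyl)naphthalen-1-ol
Product: 16 (R)-5-(tert-butyldimethylsilyloxy)-7-[1-(tert-butyldimethylsilyloxy)-4-methylpent-3-en-1-yl]-8-methoxy-3-(trimethylsilyl)naphthalene-1,4-dione
Conditions: PhI(OAc)2, MeCN/H2O, 0 °C
Reagents that add atoms: water, O
Why: Oxidative demethylation of a para-methoxyphenol by a hypervalent (trivalent) iodine reagent, in which the free naphthol of ring A is activated at oxygen, water adds at the methoxy-bearing para carbon and methanol is lost, while ring B, which has no free hydroxyl, and the trisubstituted alkene are not oxidised.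

Step 10
Reactants: 16 (R)-5-(tert-butyldimethylsilyloxy)-7-[1-(tert-butyldimethylsilyloxy)-4-methylpent-3-en-1-yl]-8-methoxy-3-(trimethylsilyl)naphthalene-1,4-dione
Product: 17 (R)-5-hydroxy-7-(1-hydroxy-4-methylpent-3-en-1-yl)-8-methoxynaphthalene-1,4-dione
Conditions: Bu4NF, AcOH, THF, 0 °C to rt
Reagents that add atoms: none
Why: Fluoride-mediated desilylation, in which Si–O cleavage frees the C5 phenol and the C1' carbinol and attack of fluoride on the silicon at C3, whose bond to the quinone carbon is polarised like that of an α-silyl enone, followed by protonation by AcOH puts hydrogen in its place, the acetic acid buffer protecting the base-sensitive quinone.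

Step 11
Reactants: 17 (R)-5-hydroxy-7-(1-hydroxy-4-methylpent-3-en-1-yl)-8-methoxynaphthalene-1,4-dione; 18 3-methylbut-2-enoic acid
Product: 19 (R)-1-(4-hydroxy-1-methoxy-5,8-dioxo-5,8-dihydronaphthalen-2-yl)-4-methylpent-3-en-1-yl 3-methylbut-2-enoate
Conditions: DCC, DMAP (cat.), CH2Cl2, 0 °C
Reagents that add atoms: none
Why: Steglich esterification, in which the C5 hydroxyl is held in a hydrogen bond to the C4 carbonyl and is a poor nucleophile, so acylation should occur only at the C1' carbinol and with retention because its C–O bond is not broken.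

**Compound list**

1 | 2,5-dihydroxybenzaldehyde | O=Cc1cc(O)ccc1O | starting material
2 | 5-(tert-butyldimethylsilyloxy)-2-hydroxybenzaldehyde | O=Cc1cc(O[Si](C)(C)C(C)(C)C)ccc1O | intermediate
3 | 3-bromo-5-(tert-butyldimethylsilyloxy)-2-hydroxybenzaldehyde | O=Cc1cc(O[Si](C)(C)C(C)(C)C)cc(Br)c1O | intermediate
4 | 3-bromo-5-(tert-butyldimethylsilyloxy)-2-methoxybenzaldehyde | COc1c(Br)cc(O[Si](C)(C)C(C)(C)C)cc1C=O | intermediate
5 | (R)-1-[3-bromo-5-(tert-butyldimethylsilyloxy)-2-methoxyphenyl]but-3-en-1-yl diisopinocampheylborinate (isopinocampheyl groups from (−)-α-pinene) | COc1c(Br)cc(O[Si](C)(C)C(C)(C)C)cc1[C@@H](CC=C)OB([C@H]1C[C@H]2C[C@@H]([C@@H]1C)C2(C)C)[C@H]1C[C@H]2C[C@@H]([C@@H]1C)C2(C)C | intermediate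
6 | (R)-1-[3-bromo-5-(tert-butyldimethylsilyloxy)-2-methoxyphenyl]but-3-en-1-ol | COc1c(Br)cc(O[Si](C)(C)C(C)(C)C)cc1[C@@H](CC=C)O | intermediate
7 | (R)-1-[3-bromo-5-(tert-butyldimethylsilyloxy)-2-methoxyphenyl]-4-methylpent-3-en-1-ol | COc1c(Br)cc(O[Si](C)(C)C(C)(C)C)cc1[C@@H](CC=C(C)C)O | intermediate
8 | (R)-1-bromo-5-(tert-butyldimethylsilyloxy)-3-[1-(tert-butyldimethylsilyloxy)-4-methylpent-3-en-1-yl]-2-methoxybenzene | COc1c(Br)cc(O[Si](C)(C)C(C)(C)C)cc1[C@@H](CC=C(C)C)O[Si](C)(C)C(C)(C)C | intermediate
9 | chromium hexacarbonyl, Cr(CO)6 | O=C=[Cr](=C=O)(=C=O)(=C=O)(=C=O)=C=O | starting material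
10 | (R)-{5-(tert-butyldimethylsilyloxy)-3-[1-(tert-butyldimethylsilyloxy)-4-methylpent-3-en-1-yl]-2-methoxyphenyl}lithium | COc1c([Li])cc(O[Si](C)(C)C(C)(C)C)cc1[C@@H](CC=C(C)C)O[Si](C)(C)C(C)(C)C | intermediate
11 | lithium pentacarbonyl[(R)-{5-(tert-butyldimethylsilyloxy)-3-[1-(tert-butyldimethylsilyloxy)-4-methylpent-3-en-1-yl]-2-methoxyphenyl}(oxido)methylidene]chromate | [Li+].[O-]C(=[Cr](=C=O)(=C=O)(=C=O)(=C=O)=C=O)c1cc(O[Si](C)(C)C(C)(C)C)cc([C@@H](CC=C(C)C)O[Si](C)(C)C(C)(C)C)c1OC | intermediate
12 | pentacarbonyl[(R)-{5-(tert-butyldimethylsilyloxy)-3-[1-(tert-butyldimethylsilyloxy)-4-methylpent-3-en-1-yl]-2-methoxyphenyl}(methoxy)methylidene]chromium | COC(=[Cr](=C=O)(=C=O)(=C=O)(=C=O)=C=O)c1cc(O[Si](C)(C)C(C)(C)C)cc([C@@H](CC=C(C)C)O[Si](C)(C)C(C)(C)C)c1OC | intermediate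
13 | trimethylsilylacetylene | C#C[Si](C)(C)C | starting material
14 | tricarbonylchromium complex of naphthol 15 (chromium η6-bound to ring A, drawn as two parts) | COc1cc([Si](C)(C)C)c(O)c2c(O[Si](C)(C)C(C)(C)C)cc([C@@H](CC=C(C)C)O[Si](C)(C)C(C)(C)C)c(OC)c12.O=C=[Cr](=C=O)=C=O | intermediate
15 | (R)-8-(tert-butyldimethylsilyloxy)-6-[1-(tert-butyldimethylsilyloxy)-4-methylpent-3-en-1-yl]-4,5-dimethoxy-2-(trimethylsilyl)naphthalen-1-ol | COc1cc([Si](C)(C)C)c(O)c2c(O[Si](C)(C)C(C)(C)C)cc([C@@H](CC=C(C)C)O[Si](C)(C)C(C)(C)C)c(OC)c12 | intermediate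
16 | (R)-5-(tert-butyldimethylsilyloxy)-7-[1-(tert-butyldimethylsilyloxy)-4-methylpent-3-en-1-yl]-8-methoxy-3-(trimethylsilyl)naphthalene-1,4-dione | COc1c([C@@H](CC=C(C)C)O[Si](C)(C)C(C)(C)C)cc(O[Si](C)(C)C(C)(C)C)c2c1C(=O)C=C([Si](C)(C)C)C2=O | intermediate
17 | (R)-5-hydroxy-7-(1-hydroxy-4-methylpent-3-en-1-yl)-8-methoxynaphthalene-1,4-dione | COc1c([C@@H](CC=C(C)C)O)cc(O)c2c1C(=O)C=CC2=O | intermediate
18 | 3-methylbut-2-enoic acid | CC(C)=CC(=O)O | starting material
19 | (R)-1-(4-hydroxy-1-methoxy-5,8-dioxo-5,8-dihydronaphthalen-2-yl)-4-methylpent-3-en-1-yl 3-methylbut-2-enoate | COc1c([C@@H](CC=C(C)C)OC(=O)C=C(C)C)cc(O)c2c1C(=O)C=CC2=O | target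

**Step count**

Total: 11 steps. Longest linear sequence: 11 steps (1 to 19); 9, 13 and 18 are bought and enter directly.

**Steps most likely to fail**

Step 8 (benzannulation). The chromium-bound silylketene may fail to cyclise and be released as a stable vinylketene, the vinylcarbene may close without CO uptake to an indene, or closure next to the silyloxy-bearing carbon may be slow. A 1,3-shift of silicon from carbon to oxygen would be harmless, since that isomer converges after steps 9 and 10. The fallback replaces the carbene annulation by an aryne cycloaddition; it sets out from bromide 8 and returns at 17. Treatment of 8 with LiN(i-Pr)2 in THF/furan from −78 °C to rt should remove the only proton ortho to bromine, expel LiBr and give the aryne between the future C8a and C4a, which furan traps by [4+2] cycloaddition as 5-(tert-butyldimethylsilyloxy)-7-[(R)-1-(tert-butyldimethylsilyloxy)-4-methylpent-3-en-1-yl]-8-methoxy-1,4-dihydro-1,4-epoxynaphthalene F1 (both bridgehead configurations, which vanish on aromatisation). A catalytic sulfonic acid (CSA, CH2Cl2, 0 °C) should open the strained oxygen bridge to the two regioisomeric naphthols, 8-(tert-butyldimethylsilyloxy)-6-[(R)-1-(tert-butyldimethylsilyloxy)-4-methylpent-3-en-1-yl]-5-methoxynaphthalen-1-ol F2 and 5-(tert-butyldimethylsilyloxy)-7-[(R)-1-(tert-butyldimethylsilyloxy)-4-methylpent-3-en-1-yl]-8-methoxynaphthalen-1-ol F3. Both are oxidised para to the hydroxyl by PhI(OCOCF3)2 in MeCN/H2O to the same quinone, (R)-5-(tert-butyldimethylsilyloxy)-7-[1-(tert-butyldimethylsilyloxy)-4-methylpent-3-en-1-yl]-8-methoxynaphthalene-1,4-dione F4, and the conditions of step 10 convert F4 into 17.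

Step 10 (fluoride desilylation). Cleavage of the C3–Si bond may lag far behind Si–O cleavage, and long exposure to fluoride may degrade the unsubstituted quinone ring by conjugate addition. The fallback removes silicon from carbon at the naphthol oxidation level with an electrophile, not from the quinone with a nucleophile; it sets out from 15 and returns at 17. Ring A of 15 is a very electron-rich arylsilane, so brief treatment with CF3CO2H in CH2Cl2 at −40 °C should bring about ipso-protodesilylation to (R)-8-(tert-butyldimethylsilyloxy)-6-[1-(tert-butyldimethylsilyloxy)-4-methylpent-3-en-1-yl]-4,5-dimethoxynaphthalen-1-ol F5; the low temperature and short contact are meant to keep the benzylic silyl ether from ionising. Oxidation of F5 as in step 9 gives the silicon-free quinone F4 of the preceding fallback, and buffered fluoride then has only Si–O bonds to break on the way to 17.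

Step 11 (esterification). Acylation may spill over to the C5 hydroxyl, DMAP may add to the unsubstituted C2=C3 bond of the quinone, or the acyl double bond may move out of conjugation through a ketene pathway. The fallback forms the ester before the phenol and C3 are unmasked; it sets out from 16 and returns at 19. An alkyl silyl ether is cleaved by acid much faster than an aryl silyl ether, so CSA in MeOH/CH2Cl2 at 0 °C should free only the C1' carbinol of 16 and give (R)-5-(tert-butyldimethylsilyloxy)-7-(1-hydroxy-4-methylpent-3-en-1-yl)-8-methoxy-3-(trimethylsilyl)naphthalene-1,4-dione F6. Acylation of F6 with 18 (DCC, catalytic DMAP, CH2Cl2, 0 °C), now without a free phenol and with C3 blocked, should give (R)-1-[4-(tert-butyldimethylsilyloxy)-1-methoxy-5,8-dioxo-6-(trimethylsilyl)-5,8-dihydronaphthalen-2-yl]-4-methylpent-3-en-1-yl 3-methylbut-2-enoate F7, and the buffered fluoride of step 10 then removes the aryl silyl ether and the carbon-bound silicon to give 19.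

Further compounds
F1 | step 8 | 5-(tert-butyldimethylsilyloxy)-7-[(R)-1-(tert-butyldimethylsilyloxy)-4-methylpent-3-en-1-yl]-8-methoxy-1,4-dihydro-1,4-epoxynaphthalene (both bridgehead configurations) | COc1c([C@@H](CC=C(C)C)O[Si](C)(C)C(C)(C)C)cc(O[Si](C)(C)C(C)(C)C)c2c1C1C=CC2O1
F2 | step 8 | 8-(tert-butyldimethylsilyloxy)-6-[(R)-1-(tert-butyldimethylsilyloxy)-4-methylpent-3-en-1-yl]-5-methoxynaphthalen-1-ol | COc1c([C@@H](CC=C(C)C)O[Si](C)(C)C(C)(C)C)cc(O[Si](C)(C)C(C)(C)C)c2c(O)cccc12
F3 | step 8 | 5-(tert-butyldimethylsilyloxy)-7-[(R)-1-(tert-butyldimethylsilyloxy)-4-methylpent-3-en-1-yl]-8-methoxynaphthalen-1-ol | COc1c([C@@H](CC=C(C)C)O[Si](C)(C)C(C)(C)C)cc(O[Si](C)(C)C(C)(C)C)c2cccc(O)c12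
F4 | step 8 | (R)-5-(tert-butyldimethylsilyloxy)-7-[1-(tert-butyldimethylsilyloxy)-4-methylpent-3-en-1-yl]-8-methoxynaphthalene-1,4-dione | COc1c([C@@H](CC=C(C)C)O[Si](C)(C)C(C)(C)C)cc(O[Si](C)(C)C(C)(C)C)c2c1C(=O)C=CC2=O
F5 | step 10 | (R)-8-(tert-butyldimethylsilyloxy)-6-[1-(tert-butyldimethylsilyloxy)-4-methylpent-3-en-1-yl]-4,5-dimethoxynaphthalen-1-ol | COc1ccc(O)c2c(O[Si](C)(C)C(C)(C)C)cc([C@@H](CC=C(C)C)O[Si](C)(C)C(C)(C)C)c(OC)c12
F6 | step 11 | (R)-5-(tert-butyldimethylsilyloxy)-7-(1-hydroxy-4-methylpent-3-en-1-yl)-8-methoxy-3-(trimethylsilyl)naphthalene-1,4-dione | COc1c([C@@H](CC=C(C)C)O)cc(O[Si](C)(C)C(C)(C)C)c2c1C(=O)C=C([Si](C)(C)C)C2=O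
F7 | step 11 | (R)-1-[4-(tert-butyldimethylsilyloxy)-1-methoxy-5,8-dioxo-6-(trimethylsilyl)-5,8-dihydronaphthalen-2-yl]-4-methylpent-3-en-1-yl 3-methylbut-2-enoate | COc1c([C@@H](CC=C(C)C)OC(=O)C=C(C)C)cc(O[Si](C)(C)C(C)(C)C)c2c1C(=O)C=C([Si](C)(C)C)C2=O
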